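The data stem from a simulated flask on assumed constants; the scatter is artificial.

Don't book everything the readings leave unaccounted as open dimer. The next run hangs on this: change the charge or change the time.

| flask | starting material | remark | time |
|---|---|---|---|
| midnight | 0.25 M | run made earlier |  |
| dusk | 0.55 M | run made earlier |  |
| flask | 0.37 M |  | 20 h |

| run | time / h | starting material / % | ring / % |
|---|---|---|---|
| midnight | 1.33 | 77.6 | 9.7 |
| midnight | 2.50 | 63.1 | 15.8 |
| midnight | 5.00 | 43.3 | 27.5 |
| midnight | 8.00 | 30.4 | 34.4 |
| midnight | 15.0 | 17.7 | 47.8 |
| dusk | 3.00 | 52.9 | 17.5 |
| dusk | 6.00 | 33.1 | 27.4 |
| dusk | 10.0 | 23.3 | 36.2 |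
| dusk | 12.0 | 19.9 | 39.4 |
| dusk | 15.0 | 17.2 | 44.1 |

(each reading ± 0.5 percentage points)

- the state of affairs at 20 h: stopped, and by what, or still going (all of the starting material has reacted / it is still moving / forward and back rates have come level)
- share of the starting material used up at 20 h
- ring at 20 h, in percent of the starting material charged
- open dimer at 20 h, in percent of the starting material charged

- percentages count the starting material that a species holds: one open dimer counts as two
- what was read earlier has a scatter of 0.5 percentage points, one standard deviation
- what has gone from starting material into another species counts as reacted, even if it can come back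
- a reading or a percentage of ring counts all its forms, free or not
- the reaction counts as stopped when no species that holds the starting material changes by six tenths of a point or more over the second half of the time

At 15.0 h the gap beside starting material and ring is 34.5% in the midnight run and 38.7% in the dusk run, though the charge went from 0.25 M to 0.55 M. A dimer needs two molecules to meet, so its share should grow with the charge; this gap grew by 4.2 percentage points. Divide each gap by the starting material beside it and run the two ratios back to zero charge. That gives 1.70, the hold-back ratio: parts kept in reserve per part of free starting material, a reading that carries the scatter of the runs.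

Assume, for this reckoning, that the exchange stays level (a pre-equilibrium). Over the last two readings of the midnight run, ring grows at 0.0796 h⁻¹ on free starting material, so on that assumption free plus reserve drain at that rate divided by one plus the ratio, a half-life of 23.5 h. Interpolate this flask at 15.0 h, 17.5% starting material and 46.3% ring, and drain on to 20 h. I get 15.1% starting material, 52.8% ring, 25.6% in reserve and 6.46% open dimer. In my reckoning for this flask the reserve exceeds the dimer, so leave the charge at 0.37 M and change the time.

The forecast, that “the dimer drains back through starting material to ring”, says it is still moving, with 86% used up, ring 52% and open dimer 34%, which parts from my reckoning on the dimer. The flask gives: it is still moving, 85.6% used up, ring 52.4%, open dimer 8.91%.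

    starting material ⇌ dormant form (K = 1.29, k = 0.0772 h⁻¹)
    starting material → ring (k = 0.0801 h⁻¹)
    crystals ⇌ ring, rate k3*(cs3 - [ring]) while solid is left; crystals form when [ring] > cs3 (solubility = 0.0710 M, k = 2.06 h⁻¹)
    2 starting material ⇌ open dimer (K = 1.70 L mol⁻¹, k = 0.0950 L mol⁻¹ h⁻¹)
    starting material → decomposition product (k = 3.54 × 10⁻⁵ h⁻¹)

The reserve is the dormant form, 24.3% at 20.0 h; the ratio times the 14.4% of starting material gives 24.5%. But the level exchange was a stand-in: dormant form over starting material in this flask is 1.07 at 10.0 h and 1.69 at 20.0 h. This flask has not come to rest: the largest share moved 14 points over the second half, and my drain half-life is longer than the time. At 200 h conversion stands at 99.8%, ring at 99.4% and open dimer at 0%.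

Drain the same flask on to 72.0 h: the ratio gives 3.26% starting material. The computed result is 4.17%, with ring at 86.2%.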